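**Plan**

1. Retrosynthesis: the aryl acetate (a protecting group) is removed last; the C13–C14 bond of the hexacosanoyl chain is cut into two primary alkyl radicals, each traced back to a CO2H group; the ester O–CH2 bond to tyrosol and a tert-butyl ester are cut last.
2. Forward: tyrosol is esterified at its aliphatic OH with mono-tert-butyl tetradecanedioate, the phenol is acetylated, the tert-butyl ester is removed, and the C26 chain is joined C13 + C13 by a mixed Kolbe electrolysis with tetradecanoic acid; deacetylation ends the route.
3. Enabling feature: C13 and C14 lie in the unbranched, heteroatom-free C2–C25 methylene run, twelve CH2 groups from the ester carbon C1 and far from the benzene ring. Each can therefore be generated as an unstabilised primary radical from a carboxylate, and the two like-polarity carbons are joined at the anode with loss of two CO2.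
4. Helper: the acetate makes the benzene ring electron-poor enough to survive the anode; it is taken off in step 5.
5. Stereochemistry: the target has no stereocentre and no C=C bond, so none is set.

Key step: step 4

Remark: 14-tert-butoxy-14-oxotetradecanoic acid (2) is taken as a purchasable lipidation building block.

**Route**

Step 1
Reactants: 1 tyrosol [4-(2-hydroxyethyl)phenol]; 2 14-tert-butoxy-14-oxotetradecanoic acid
Product: 3 1-tert-butyl 14-[2-(4-hydroxyphenyl)ethyl] tetradecanedioate
Conditions: PPh3, DIAD, THF, 0 °C → rt
Reagents that add atoms: none
Why: Mitsunobu esterification; only the aliphatic OH is activated as an alkoxyphosphonium ion, and the carboxylic acid (far more acidic than the phenol) is the nucleophile, so the primary alcohol should be esterified with the phenol left free.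

Step 2
Reactants: 3 1-tert-butyl 14-[2-(4-hydroxyphenyl)ethyl] tetradecanedioate
Product: 4 1-tert-butyl 14-[2-(4-acetoxyphenyl)ethyl] tetradecanedioate
Conditions: Ac2O, pyridine, DMAP (cat.), CH2Cl2, 0 °C → rt
Reagents that add atoms: acetic anhydride CC(=O)OC(C)=O
Why: Standard O-acetylation of the only free hydroxyl group (nucleophilic acyl substitution); both alkyl esters are inert.

Step 3
Reactants: 4 1-tert-butyl 14-[2-(4-acetoxyphenyl)ethyl] tetradecanedioate
Product: 5 14-[2-(4-acetoxyphenyl)ethoxy]-14-oxotetradecanoic acid
Conditions: TFA/CH2Cl2 (1:2), rt; toluene co-evaporation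
Reagents that add atoms: none
Why: Acidolysis of the tert-butyl ester by the tert-butyl cation (E1) pathway; the primary alkyl ester and the aryl acetate cannot ionise in this way and should survive anhydrous TFA.

Step 4
Reactants: 5 14-[2-(4-acetoxyphenyl)ethoxy]-14-oxotetradecanoic acid; 6 tetradecanoic acid (myristic acid)
Product: 7 2-(4-acetoxyphenyl)ethyl hexacosanoate
Conditions: 6 (5 equiv), KOH (5 mol% of total CO2H), MeOH, Pt anode/Pt cathode, undivided cell, ca. 0.2 A cm−2, 45–50 °C, stopped at ca. 90% of the theoretical charge while still acidic
Reagents that add atoms: none
Why: Mixed Kolbe electrolysis: the carboxylates of 5 and 6 are oxidised at the platinum anode at high current density to acyloxy radicals, which lose CO2 to give the 12-(aryl-ethoxycarbonyl)dodecyl and tridecyl radicals; these build up in the anode layer and combine to form the C13–C14 bond. The closest known reaction type is the anodic cross-coupling of a fatty acid with a dicarboxylic acid half-ester, the classical chain-building route to long-chain fatty esters. No ring is closed and no stereocentre is formed. Radical coupling must win over further oxidation to a cation (Hofer–Moest path), and the substrate secures this because both radicals are primary, unbranched and carry no α-heteroatom or aryl group. Cross- versus homo-coupling is statistical; the excess of cheap 6 should send nearly all of the ester radical to 7, leaving hexacosane and a little symmetrical diester, both separable by polarity. The arene should survive because the phenol is an electron-poor acetate held far from the adsorbed carboxylate head group, and both esters should survive because the bulk stays acidic until the current is switched off.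

Step 5
Reactants: 7 2-(4-acetoxyphenyl)ethyl hexacosanoate
Product: 8 2-(4-hydroxyphenyl)ethyl hexacosanoate
Conditions: pyrrolidine (3 equiv), THF/CH2Cl2, rt; dilute aqueous HCl work-up
Reagents that add atoms: none
Why: Chemoselective aminolysis of an aryl ester; the phenoxide is a far better leaving group than the alkoxide, so the acetate should be transferred to pyrrolidine at room temperature while the unactivated long-chain alkyl ester is untouched.

**Compound list**

1 | tyrosol, 4-(2-hydroxyethyl)phenol | OCCc1ccc(O)cc1 | starting material
2 | 14-tert-butoxy-14-oxotetradecanoic acid | CC(C)(C)OC(=O)CCCCCCCCCCCCC(=O)O | starting material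
3 | 1-tert-butyl 14-[2-(4-hydroxyphenyl)ethyl] tetradecanedioate | CC(C)(C)OC(=O)CCCCCCCCCCCCC(=O)OCCc1ccc(O)cc1 | intermediate
4 | 1-tert-butyl 14-[2-(4-acetoxyphenyl)ethyl] tetradecanedioate | CC(C)(C)OC(=O)CCCCCCCCCCCCC(=O)OCCc1ccc(OC(C)=O)cc1 | intermediate
5 | 14-[2-(4-acetoxyphenyl)ethoxy]-14-oxotetradecanoic acid | OC(=O)CCCCCCCCCCCCC(=O)OCCc1ccc(OC(C)=O)cc1 | intermediate
6 | tetradecanoic acid (myristic acid) | CCCCCCCCCCCCCC(=O)O | starting material
7 | 2-(4-acetoxyphenyl)ethyl hexacosanoate | CCCCCCCCCCCCCCCCCCCCCCCCCC(=O)OCCc1ccc(OC(C)=O)cc1 | intermediate
8 | 2-(4-hydroxyphenyl)ethyl hexacosanoate | CCCCCCCCCCCCCCCCCCCCCCCCCC(=O)OCCc1ccc(O)cc1 | target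

**Summary**

Total step count: 5. Longest linear sequence: 5 steps (1 and 2 → 3 → 4 → 5 → 7 → 8); tetradecanoic acid 6 enters in step 4.

**Steps most likely to fail**

Step 4 (mixed Kolbe electrolysis). The half-ester may be lost to statistical homo-coupling, the anode may be passivated by waxy deposits, the aromatic ring may be oxidised, or the aryl acetate may be methanolysed in the basic cathode layer, after which the freed phenol would be oxidised. Fallback, setting out from 5 and returning at 7: acid 5 would be condensed with N-hydroxyphthalimide (DIC, cat. DMAP, CH2Cl2) to the redox-active ester 2-(4-acetoxyphenyl)ethyl 1,3-dioxoisoindolin-2-yl tetradecanedioate F1. Commercial 1-bromotridecane (CCCCCCCCCCCCCBr) would be converted with Mg in THF into tridecylmagnesium bromide F2 and then with ZnCl2 (0.5 equiv) into ditridecylzinc F3. A nickel-catalysed decarboxylative alkyl–alkyl Negishi coupling of F1 with F3 (NiCl2·glyme, 4,4'-di-tert-butyl-2,2'-bipyridine, THF/DMF, rt) should then give 7 under reductive conditions that cannot oxidise the arene.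

Step 5 (selective deacetylation). The alkyl ester may be cleaved alongside the acetate, or the waxy substrate may react incompletely because of poor solubility. Fallback, setting out from 7 and returning at 8: both esters would be saponified deliberately (LiOH, THF/MeOH/H2O, 50 °C, then HCl) to hexacosanoic acid F4, which is easily purified by crystallisation. F4 would then be re-esterified with tyrosol 1 under the phenol-sparing Mitsunobu conditions of step 1 (PPh3, DIAD, THF) to give 8 directly.

Step 1 (chemoselective Mitsunobu). The phenol may compete as a nucleophile, giving aryl alkyl ether oligomers of tyrosol, and the product may be hard to separate from phosphine oxide and hydrazide. Fallback, setting out from 1 and returning at 4: the phenol would be acetylated first through its phenoxide (Ac2O, 1 equiv aqueous NaOH, 0 °C) to 4-(2-hydroxyethyl)phenyl acetate F5. The remaining primary alcohol would then be acylated with 2 by carbodiimide coupling (EDC·HCl, 5 mol% DMAP, CH2Cl2, 0 °C) to give 4, bypassing 3.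

**Further compounds**

F1 | step 4 | 2-(4-acetoxyphenyl)ethyl 1,3-dioxoisoindolin-2-yl tetradecanedioate | CC(=O)Oc1ccc(CCOC(=O)CCCCCCCCCCCCC(=O)ON2C(=O)c3ccccc3C2=O)cc1
F2 | step 4 | tridecylmagnesium bromide | CCCCCCCCCCCCC[Mg]Br
F3 | step 4 | ditridecylzinc | CCCCCCCCCCCCC[Zn]CCCCCCCCCCCCC
F4 | step 5 | hexacosanoic acid | CCCCCCCCCCCCCCCCCCCCCCCCCC(=O)O
F5 | step 1 | 4-(2-hydroxyethyl)phenyl acetate | CC(=O)Oc1ccc(CCO)cc1
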